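**Strategy**

The route rests on building ring B de novo instead of alkylating a resorcinol. Ring B carries oxygen at C2' and C4', the hydrated geranyl chain at C3' between them and C3 of ring C at C1'; a vinylketene–siloxyalkyne benzannulation gives exactly this pattern. An (E)-α-diazo enone, whose silyloxyethyl arm is the future C3–C4 unit, is photolysed to a vinylketene that captures a triisopropylsiloxyalkyne bearing the whole chain; the bonds C2'–C3', C4'–C5' and C1'–C2' and ring B form in one operation. The arylethanol obtained is joined to a phloroglucinol unit as a deoxybenzoin, closed to the isoflavone, and C3 is set by asymmetric transfer hydrogenation followed by reoxidation.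

Key step: step 8

Remark: the target is (3S) by CIP analysis of the given SMILES, and the chain alkene is E.
Remark: the two-carbon arm at C1' passes through the key step as a silyl-protected 2-hydroxyethyl group. An ester there would make the diazo enone a glutaconate-type carbon acid, and its only access would be acylation of diazomethane by an enoyl chloride, which suffers from dipolar cycloaddition.
Assumption: every compound marked as starting material in the compound list is taken as commercially available.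

**Route**

Step 1
Reactants: 1 geranyl acetate
Product: 4 (2E)-3,7-dimethyloct-2-ene-1,7-diol, via acetoxymercurio alcohol 2 (not isolated), via hydroxy acetate 3 (not isolated)
Conditions: Hg(OAc)2, THF/H2O, rt; NaBH4, aq NaOH, 0 °C; then MeOH, rt
Reagents that add atoms: water, O
Why: Markovnikov oxymercuration–demercuration should hydrate only the electron-rich C6=C7 alkene, because the allylic acetate deactivates C2=C3, and the alkaline medium then saponifies the acetate (ester hydrolysis) in the same flask.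

Step 2
Reactants: 4 (2E)-3,7-dimethyloct-2-ene-1,7-diol
Product: 6 (6E)-8-chloro-2,6-dimethyloct-6-en-2-ol, via allylic mesylate 5 (not isolated)
Conditions: MsCl, LiCl, 2,4,6-collidine, DMF, 0 °C
Reagents that add atoms: lithium chloride, [Li+].[Cl-]
Why: Allylic chlorination through the mesylate (sulfonylation of the primary allylic hydroxyl, then SN2 displacement by chloride) should proceed without allylic transposition or loss of the E geometry, the tertiary alcohol being too hindered to be sulfonylated.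

Step 3
Reactants: 6 (6E)-8-chloro-2,6-dimethyloct-6-en-2-ol
Product: 7 {[(6E)-8-chloro-2,6-dimethyloct-6-en-2-yl]oxy}triethylsilane
Conditions: TESOTf, 2,6-lutidine, CH2Cl2, −78 to 0 °C
Reagents that add atoms: triethylsilyl triflate, CC[Si](CC)(CC)OS(=O)(=O)C(F)(F)F
Why: Silylation with a silyl triflate and a hindered pyridine base is the reliable way to protect a tertiary alcohol, and the low temperature leaves the allylic chloride untouched.

Step 4
Reactants: 7 {[(6E)-8-chloro-2,6-dimethyloct-6-en-2-yl]oxy}triethylsilane; 8 ethynylmagnesium bromide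
Product: 9 {[(6E)-2,6-dimethyldec-6-en-9-yn-2-yl]oxy}triethylsilane
Conditions: CuCl (cat.), THF, 0 to 50 °C
Reagents that add atoms: none
Why: Copper-catalysed cross-coupling of an alkynyl Grignard reagent with a primary allylic chloride should give the 1,4-enyne by attack at the unhindered terminus with the E alkene retained.

Step 5
Reactants: 9 {[(6E)-2,6-dimethyldec-6-en-9-yn-2-yl]oxy}triethylsilane
Product: 12 triisopropyl{[(4E)-5,9-dimethyl-9-(triethylsilyloxy)dec-4-en-1-yn-1-yl]oxy}silane, via lithium acetylide 10 (not isolated), via lithium ynolate 11 (not isolated)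
Conditions: n-BuLi, THF, −78 °C; LiOOt-Bu (from t-BuOOH, LiN(SiMe3)2), −78 to 0 °C; TIPSOTf, −78 to 0 °C
Reagents that add atoms: tert-butyl hydroperoxide, CC(C)(C)OO; triisopropylsilyl triflate, CC(C)[Si](OS(=O)(=O)C(F)(F)F)(C(C)C)C(C)C
Why: Oxygen-atom transfer from lithium tert-butyl peroxide to the lithium acetylide gives the ynolate, and O-silylation by the bulky silyl triflate gives the siloxyalkyne (ynolate formation–silylation), with the tertiary silyl ether inert throughout.

Step 6
Reactants: 13 3-(tert-butyldimethylsilyloxy)propanal; 14 1-(triphenylphosphoranylidene)propan-2-one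
Product: 15 (3E)-6-(tert-butyldimethylsilyloxy)hex-3-en-2-one
Conditions: CH2Cl2, rt
Reagents that add atoms: none
Why: Wittig olefination with a ketone-stabilised ylide should give the E enone.

Step 7
Reactants: 15 (3E)-6-(tert-butyldimethylsilyloxy)hex-3-en-2-one
Product: 17 (3E)-6-(tert-butyldimethylsilyloxy)-1-diazohex-3-en-2-one, via trifluoroacetyl diketone 16 (not isolated)
Conditions: LiN(SiMe3)2, THF, −78 °C; CF3CO2CH2CF3; then MsN3, Et3N, H2O, MeCN, rt
Reagents that add atoms: methanesulfonyl azide, CS(=O)(=O)N=[N+]=[N-]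
Why: Kinetic deprotonation at the methyl group, trifluoroacetylation and detrifluoroacetylative diazo transfer from the sulfonyl azide to the activated diketone should give the α'-diazo enone under conditions to which the enone and the silyl ether are inert.

Step 8
Reactants: 12 triisopropyl{[(4E)-5,9-dimethyl-9-(triethylsilyloxy)dec-4-en-1-yn-1-yl]oxy}silane; 17 (3E)-6-(tert-butyldimethylsilyloxy)-1-diazohex-3-en-2-one
Product: 22 2-[(2E)-3,7-dimethyl-7-(triethylsilyloxy)oct-2-en-1-yl]-6-[2-(tert-butyldimethylsilyloxy)ethyl]-3-(triisopropylsilyloxy)phenol, via vinylketene 18 (not isolated), via vinylcyclobutenone 19 (not isolated), via dienylketene 20 (not isolated), via cyclohexadienone 21 (not isolated)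
Conditions: hν (254 nm), degassed ClCH2CH2Cl, rt; then 80 °C
Reagents that add atoms: none
Why: Light expels dinitrogen from 17 and Wolff rearrangement (1,2-shift of the alkenyl group) gives vinylketene 18, which adds siloxyalkyne 12 in a [2+2] cycloaddition to give 4-alkenylcyclobutenone 19. Conrotatory 4π electrocyclic opening of 19 gives dienylketene 20, and ring B closes by thermal disrotatory 6π electrocyclisation of 20 (bond C1'–C2') to cyclohexadienone 21, which tautomerises to phenol 22. The closest known reaction type is the photochemical Danheiser benzannulation of α-diazo enones with siloxyalkynes, which gives resorcinol monosilyl ethers. No stereocentre is created, since the only sp3 ring carbon of 21 is lost on aromatisation. The step needs one orientation in the [2+2] addition, and the polarity of the partners secures it: the chain-bearing alkyne carbon, made nucleophilic by the siloxy oxygen, bonds to the electrophilic ketene carbonyl carbon (C2'–C3') and the oxygen-bearing carbon to the ketene α-carbon (C4'–C5'), so the chain ends at C3' between the two oxygens. The isolated trisubstituted alkene of the chain is far less nucleophilic than the ynol ether and should not intercept the ketene, and every hydroxyl group is silylated so that none can add to it.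

Step 9
Reactants: 22 2-[(2E)-3,7-dimethyl-7-(triethylsilyloxy)oct-2-en-1-yl]-6-[2-(tert-butyldimethylsilyloxy)ethyl]-3-(triisopropylsilyloxy)phenol
Product: 23 2-[(2E)-7-hydroxy-3,7-dimethyloct-2-en-1-yl]-4-(2-hydroxyethyl)benzene-1,3-diol
Conditions: Bu4NF (excess), THF, rt to 40 °C
Reagents that add atoms: none
Why: Fluoride-induced desilylation should cleave the aryl triisopropylsilyl, primary tert-butyldimethylsilyl and tertiary triethylsilyl ethers alike, which frees the primary alcohol for oxidation and the phenols for a protecting group that the later organometallic and redox steps tolerate.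

Step 10
Reactants: 23 2-[(2E)-7-hydroxy-3,7-dimethyloct-2-en-1-yl]-4-(2-hydroxyethyl)benzene-1,3-diol
Product: 24 2-{3-[(2E)-7-hydroxy-3,7-dimethyloct-2-en-1-yl]-2,4-bis(methoxymethoxy)phenyl}ethan-1-ol
Conditions: MOMCl, K2CO3, acetone, 0 °C to rt
Reagents that add atoms: chloromethyl methyl ether, COCCl
Why: Williamson-type O-alkylation with carbonate as base should touch only the two phenols, since the aliphatic alcohols are not deprotonated.

Step 11
Reactants: 24 2-{3-[(2E)-7-hydroxy-3,7-dimethyloct-2-en-1-yl]-2,4-bis(methoxymethoxy)phenyl}ethan-1-ol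
Product: 25 2-{3-[(2E)-7-hydroxy-3,7-dimethyloct-2-en-1-yl]-2,4-bis(methoxymethoxy)phenyl}acetaldehyde
Conditions: Dess–Martin periodinane, CH2Cl2, 0 °C to rt
Reagents that add atoms: none
Why: Dess–Martin oxidation converts the primary alcohol into the arylacetaldehyde under near-neutral conditions, and the tertiary alcohol cannot be oxidised.

Step 12
Reactants: 26 phloroglucinol
Product: 27 1,3,5-tris(methoxymethoxy)benzene
Conditions: NaH, MOMCl, DMF, 0 °C to rt
Reagents that add atoms: chloromethyl methyl ether, COCCl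
Why: Threefold Williamson etherification of the phenoxides gives the tris-acetal that directs the later lithiation.

Step 13
Reactants: 27 1,3,5-tris(methoxymethoxy)benzene; 25 2-{3-[(2E)-7-hydroxy-3,7-dimethyloct-2-en-1-yl]-2,4-bis(methoxymethoxy)phenyl}acetaldehyde
Product: 30 (6E)-8-{3-[2-hydroxy-2-[2,4,6-tris(methoxymethoxy)phenyl]ethyl]-2,6-bis(methoxymethoxy)phenyl}-2,6-dimethyloct-6-en-2-ol (racemic at the carbinol carbon), via aryllithium 28 (not isolated), via arylcerium dichloride 29 (not isolated)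
Conditions: 27 (excess), n-BuLi, THF, 0 °C; CeCl3, −78 °C; then 25, −78 to −40 °C
Reagents that add atoms: none
Why: Directed ortho-lithiation between two methoxymethyl ethers, transmetalation to the weakly basic organocerium reagent and 1,2-addition to the enolisable aldehyde should give the carbinol, whose new stereocentre is formed without control and is removed in the next step; the excess of aryl-metal absorbs the tertiary hydroxyl proton.

Step 14
Reactants: 30 (6E)-8-{3-[2-hydroxy-2-[2,4,6-tris(methoxymethoxy)phenyl]ethyl]-2,6-bis(methoxymethoxy)phenyl}-2,6-dimethyloct-6-en-2-ol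
Product: 31 2-{3-[(2E)-7-hydroxy-3,7-dimethyloct-2-en-1-yl]-2,4-bis(methoxymethoxy)phenyl}-1-[2,4,6-tris(methoxymethoxy)phenyl]ethan-1-one
Conditions: Dess–Martin periodinane, CH2Cl2, 0 °C to rt
Reagents that add atoms: none
Why: Dess–Martin oxidation of the secondary carbinol gives the deoxybenzoin and leaves the tertiary alcohol, the acetals and the alkene alone.

Step 15
Reactants: 31 2-{3-[(2E)-7-hydroxy-3,7-dimethyloct-2-en-1-yl]-2,4-bis(methoxymethoxy)phenyl}-1-[2,4,6-tris(methoxymethoxy)phenyl]ethan-1-one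
Product: 32 1-[2-hydroxy-4,6-bis(methoxymethoxy)phenyl]-2-{3-[(2E)-7-hydroxy-3,7-dimethyloct-2-en-1-yl]-2,4-bis(methoxymethoxy)phenyl}ethan-1-one
Conditions: MgBr2·OEt2, Et2O/CH2Cl2, 0 °C to rt
Reagents that add atoms: none
Why: Chelation of MgBr2 between the ketone oxygen and an ortho acetal oxygen activates only that methoxymethyl group for attack by bromide (chelation-assisted ether cleavage ortho to a carbonyl group), and the magnesium phenoxide formed shields the second ortho acetal.

Step 16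
Reactants: 32 1-[2-hydroxy-4,6-bis(methoxymethoxy)phenyl]-2-{3-[(2E)-7-hydroxy-3,7-dimethyloct-2-en-1-yl]-2,4-bis(methoxymethoxy)phenyl}ethan-1-one
Product: 34 3-{3-[(2E)-7-hydroxy-3,7-dimethyloct-2-en-1-yl]-2,4-bis(methoxymethoxy)phenyl}-5,7-bis(methoxymethoxy)-4H-chromen-4-one, via enaminone 33 (not isolated)
Conditions: Me2NCH(OMe)2, toluene, 90 °C
Reagents that add atoms: N,N-dimethylformamide dimethyl acetal, COC(OC)N(C)C
Why: Condensation of the amide acetal at the doubly activated methylene gives the enaminone, and addition–elimination by the ortho phenol closes ring C (isoflavone synthesis from a 2-hydroxydeoxybenzoin).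

Step 17
Reactants: 34 3-{3-[(2E)-7-hydroxy-3,7-dimethyloct-2-en-1-yl]-2,4-bis(methoxymethoxy)phenyl}-5,7-bis(methoxymethoxy)-4H-chromen-4-one
Product: 36 (3S,4S)-3-{3-[(2E)-7-hydroxy-3,7-dimethyloct-2-en-1-yl]-2,4-bis(methoxymethoxy)phenyl}-5,7-bis(methoxymethoxy)chroman-4-ol, via racemic isoflavanone 35 (not isolated)
Conditions: RuCl[(S,S)-TsDPEN](p-cymene) (cat.), HCO2H/Et3N, EtOAc, 40 °C
Reagents that add atoms: none
Why: Noyori-type asymmetric transfer hydrogenation first reduces the C2=C3 bond to the configurationally labile isoflavanone and then reduces the ketone under dynamic kinetic resolution; the (S,S) catalyst is expected, by the usual sense for aryl ketones, to set C4 as S (the antipodal catalyst would be used if the sense proved opposite), and hydride delivery anti to the C3 aryl group sets C3 as S in the cis alcohol.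

Step 18
Reactants: 36 (3S,4S)-3-{3-[(2E)-7-hydroxy-3,7-dimethyloct-2-en-1-yl]-2,4-bis(methoxymethoxy)phenyl}-5,7-bis(methoxymethoxy)chroman-4-ol
Product: 37 (3S)-3-{3-[(2E)-7-hydroxy-3,7-dimethyloct-2-en-1-yl]-2,4-bis(methoxymethoxy)phenyl}-5,7-bis(methoxymethoxy)chroman-4-one
Conditions: Dess–Martin periodinane, CH2Cl2, 0 °C
Reagents that add atoms: none
Why: Dess–Martin oxidation under base-free conditions returns the C4 ketone, and C3, which is not involved, should keep its S configuration.

Step 19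
Reactants: 37 (3S)-3-{3-[(2E)-7-hydroxy-3,7-dimethyloct-2-en-1-yl]-2,4-bis(methoxymethoxy)phenyl}-5,7-bis(methoxymethoxy)chroman-4-one
Product: 38 (3S)-5,7-dihydroxy-3-{2,4-dihydroxy-3-[(2E)-7-hydroxy-3,7-dimethyloct-2-en-1-yl]phenyl}chroman-4-one
Conditions: HCl, MeOH, 0 °C to rt
Reagents that add atoms: none
Why: Acid-catalysed transacetalisation to methanol removes the four methoxymethyl groups; dilute acid at low temperature is chosen because base would enolise C3 and stronger acid would add a phenol to the chain alkene.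

**Compound list**

1 | geranyl acetate | CC(C)=CCC/C(C)=C/COC(C)=O | starting material
2 | (2E)-6-(acetoxymercurio)-7-hydroxy-3,7-dimethyloct-2-en-1-yl acetate (racemic at C6) | C/C(=C\COC(C)=O)CCC([Hg]OC(C)=O)C(C)(C)O | intermediate
3 | (2E)-7-hydroxy-3,7-dimethyloct-2-en-1-yl acetate | C/C(=C\COC(C)=O)CCCC(C)(C)O | intermediate
4 | (2E)-3,7-dimethyloct-2-ene-1,7-diol | C/C(=C\CO)CCCC(C)(C)O | intermediate
5 | (2E)-7-hydroxy-3,7-dimethyloct-2-en-1-yl methanesulfonate | C/C(=C\COS(C)(=O)=O)CCCC(C)(C)O | intermediate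
6 | (6E)-8-chloro-2,6-dimethyloct-6-en-2-ol | C/C(=C\CCl)CCCC(C)(C)O | intermediate
7 | {[(6E)-8-chloro-2,6-dimethyloct-6-en-2-yl]oxy}triethylsilane | C/C(=C\CCl)CCCC(C)(C)O[Si](CC)(CC)CC | intermediate
8 | ethynylmagnesium bromide | C#C[Mg]Br | starting material
9 | {[(6E)-2,6-dimethyldec-6-en-9-yn-2-yl]oxy}triethylsilane | C/C(=C\CC#C)CCCC(C)(C)O[Si](CC)(CC)CC | intermediate
10 | [(4E)-5,9-dimethyl-9-(triethylsilyloxy)dec-4-en-1-yn-1-yl]lithium | C/C(=C\CC#C[Li])CCCC(C)(C)O[Si](CC)(CC)CC | intermediate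
11 | lithium (4E)-5,9-dimethyl-9-(triethylsilyloxy)dec-4-en-1-yn-1-olate | C/C(=C\CC#CO[Li])CCCC(C)(C)O[Si](CC)(CC)CC | intermediate
12 | triisopropyl{[(4E)-5,9-dimethyl-9-(triethylsilyloxy)dec-4-en-1-yn-1-yl]oxy}silane | C/C(=C\CC#CO[Si](C(C)C)(C(C)C)C(C)C)CCCC(C)(C)O[Si](CC)(CC)CC | intermediate
13 | 3-(tert-butyldimethylsilyloxy)propanal | CC(C)(C)[Si](C)(C)OCCC=O | starting material
14 | 1-(triphenylphosphoranylidene)propan-2-one | CC(=O)C=P(c1ccccc1)(c1ccccc1)c1ccccc1 | starting material
15 | (3E)-6-(tert-butyldimethylsilyloxy)hex-3-en-2-one | CC(=O)/C=C/CCO[Si](C)(C)C(C)(C)C | intermediate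
16 | (5E)-8-(tert-butyldimethylsilyloxy)-1,1,1-trifluorooct-5-ene-2,4-dione | O=C(CC(=O)/C=C/CCO[Si](C)(C)C(C)(C)C)C(F)(F)F | intermediate
17 | (3E)-6-(tert-butyldimethylsilyloxy)-1-diazohex-3-en-2-one | [N-]=[N+]=CC(=O)/C=C/CCO[Si](C)(C)C(C)(C)C | intermediate
18 | (3E)-6-(tert-butyldimethylsilyloxy)hexa-1,3-dien-1-one | O=C=C/C=C/CCO[Si](C)(C)C(C)(C)C | intermediate
19 | 4-[(1E)-4-(tert-butyldimethylsilyloxy)but-1-en-1-yl]-2-[(2E)-3,7-dimethyl-7-(triethylsilyloxy)oct-2-en-1-yl]-3-(triisopropylsilyloxy)cyclobut-2-en-1-one (racemic) | O=C1C(C/C=C(\C)CCCC(C)(C)O[Si](CC)(CC)CC)=C(O[Si](C(C)C)(C(C)C)C(C)C)C1/C=C/CCO[Si](C)(C)C(C)(C)C | intermediate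
20 | (5E)-8-(tert-butyldimethylsilyloxy)-2-[(2E)-3,7-dimethyl-7-(triethylsilyloxy)oct-2-en-1-yl]-3-(triisopropylsilyloxy)octa-1,3,5-trien-1-one | O=C=C(C/C=C(\C)CCCC(C)(C)O[Si](CC)(CC)CC)C(O[Si](C(C)C)(C(C)C)C(C)C)=C/C=C/CCO[Si](C)(C)C(C)(C)C | intermediate
21 | 6-[2-(tert-butyldimethylsilyloxy)ethyl]-2-[(2E)-3,7-dimethyl-7-(triethylsilyloxy)oct-2-en-1-yl]-3-(triisopropylsilyloxy)cyclohexa-2,4-dien-1-one (racemic) | O=C1C(C/C=C(\C)CCCC(C)(C)O[Si](CC)(CC)CC)=C(O[Si](C(C)C)(C(C)C)C(C)C)C=CC1CCO[Si](C)(C)C(C)(C)C | intermediate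
22 | 2-[(2E)-3,7-dimethyl-7-(triethylsilyloxy)oct-2-en-1-yl]-6-[2-(tert-butyldimethylsilyloxy)ethyl]-3-(triisopropylsilyloxy)phenol | C/C(=C\Cc1c(O[Si](C(C)C)(C(C)C)C(C)C)ccc(CCO[Si](C)(C)C(C)(C)C)c1O)CCCC(C)(C)O[Si](CC)(CC)CC | intermediate
23 | 2-[(2E)-7-hydroxy-3,7-dimethyloct-2-en-1-yl]-4-(2-hydroxyethyl)benzene-1,3-diol | C/C(=C\Cc1c(O)ccc(CCO)c1O)CCCC(C)(C)O | intermediate
24 | 2-{3-[(2E)-7-hydroxy-3,7-dimethyloct-2-en-1-yl]-2,4-bis(methoxymethoxy)phenyl}ethan-1-ol | C/C(=C\Cc1c(OCOC)ccc(CCO)c1OCOC)CCCC(C)(C)O | intermediate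
25 | 2-{3-[(2E)-7-hydroxy-3,7-dimethyloct-2-en-1-yl]-2,4-bis(methoxymethoxy)phenyl}acetaldehyde | C/C(=C\Cc1c(OCOC)ccc(CC=O)c1OCOC)CCCC(C)(C)O | intermediate
26 | phloroglucinol | Oc1cc(O)cc(O)c1 | starting material
27 | 1,3,5-tris(methoxymethoxy)benzene | COCOc1cc(OCOC)cc(OCOC)c1 | intermediate
28 | [2,4,6-tris(methoxymethoxy)phenyl]lithium | COCOc1cc(OCOC)c([Li])c(OCOC)c1 | intermediate
29 | dichloro[2,4,6-tris(methoxymethoxy)phenyl]cerium | COCOc1cc(OCOC)c([Ce](Cl)Cl)c(OCOC)c1 | intermediate
30 | (6E)-8-{3-[2-hydroxy-2-[2,4,6-tris(methoxymethoxy)phenyl]ethyl]-2,6-bis(methoxymethoxy)phenyl}-2,6-dimethyloct-6-en-2-ol (racemic) | C/C(=C\Cc1c(OCOC)ccc(CC(O)c2c(OCOC)cc(OCOC)cc2OCOC)c1OCOC)CCCC(C)(C)O | intermediate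
31 | 2-{3-[(2E)-7-hydroxy-3,7-dimethyloct-2-en-1-yl]-2,4-bis(methoxymethoxy)phenyl}-1-[2,4,6-tris(methoxymethoxy)phenyl]ethan-1-one | C/C(=C\Cc1c(OCOC)ccc(CC(=O)c2c(OCOC)cc(OCOC)cc2OCOC)c1OCOC)CCCC(C)(C)O | intermediate
32 | 1-[2-hydroxy-4,6-bis(methoxymethoxy)phenyl]-2-{3-[(2E)-7-hydroxy-3,7-dimethyloct-2-en-1-yl]-2,4-bis(methoxymethoxy)phenyl}ethan-1-one | C/C(=C\Cc1c(OCOC)ccc(CC(=O)c2c(O)cc(OCOC)cc2OCOC)c1OCOC)CCCC(C)(C)O | intermediate
33 | 3-(dimethylamino)-1-[2-hydroxy-4,6-bis(methoxymethoxy)phenyl]-2-{3-[(2E)-7-hydroxy-3,7-dimethyloct-2-en-1-yl]-2,4-bis(methoxymethoxy)phenyl}prop-2-en-1-one | C/C(=C\Cc1c(OCOC)ccc(C(=CN(C)C)C(=O)c2c(O)cc(OCOC)cc2OCOC)c1OCOC)CCCC(C)(C)O | intermediate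
34 | 3-{3-[(2E)-7-hydroxy-3,7-dimethyloct-2-en-1-yl]-2,4-bis(methoxymethoxy)phenyl}-5,7-bis(methoxymethoxy)-4H-chromen-4-one | C/C(=C\Cc1c(OCOC)ccc(C2=COc3cc(OCOC)cc(OCOC)c3C2=O)c1OCOC)CCCC(C)(C)O | intermediate
35 | racemic 3-{3-[(2E)-7-hydroxy-3,7-dimethyloct-2-en-1-yl]-2,4-bis(methoxymethoxy)phenyl}-5,7-bis(methoxymethoxy)chroman-4-one | C/C(=C\Cc1c(OCOC)ccc(C2COc3cc(OCOC)cc(OCOC)c3C2=O)c1OCOC)CCCC(C)(C)O | intermediate
36 | (3S,4S)-3-{3-[(2E)-7-hydroxy-3,7-dimethyloct-2-en-1-yl]-2,4-bis(methoxymethoxy)phenyl}-5,7-bis(methoxymethoxy)chroman-4-ol | C/C(=C\Cc1c(OCOC)ccc([C@H]2COc3cc(OCOC)cc(OCOC)c3[C@H]2O)c1OCOC)CCCC(C)(C)O | intermediate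
37 | (3S)-3-{3-[(2E)-7-hydroxy-3,7-dimethyloct-2-en-1-yl]-2,4-bis(methoxymethoxy)phenyl}-5,7-bis(methoxymethoxy)chroman-4-one | C/C(=C\Cc1c(OCOC)ccc([C@H]2COc3cc(OCOC)cc(OCOC)c3C2=O)c1OCOC)CCCC(C)(C)O | intermediate
38 | (3S)-5,7-dihydroxy-3-{2,4-dihydroxy-3-[(2E)-7-hydroxy-3,7-dimethyloct-2-en-1-yl]phenyl}chroman-4-one | C/C(=C\Cc1c(O)ccc([C@H]2COc3cc(O)cc(O)c3C2=O)c1O)CCCC(C)(C)O | target

**Step count**

Total step count: 19.
Longest linear sequence: 16 steps (steps 1 to 5, 8 to 11 and 13 to 19).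

**Steps most likely to fail**

First, step 8. The vinylketene may be consumed by dimerisation faster than the hindered ynol ether captures it, or the vinylcyclobutenone may not open and reclose to the phenol under conditions that the silyl ethers survive. Fallback, from 7 back to 24: ring B is taken from a preformed resorcinol and the chain is introduced by directed metalation. Commercial methyl 2,4-dihydroxyphenylacetate is protected (MOMCl, i-Pr2NEt) to methyl 2-[2,4-bis(methoxymethoxy)phenyl]acetate F1 and reduced (LiAlH4) to 2-[2,4-bis(methoxymethoxy)phenyl]ethanol F2. Two equivalents of n-BuLi deprotonate the alcohol and lithiate the ring position between the two acetal oxygens; after addition of CuBr·SMe2, alkylation with allylic chloride 7 should give the chain-bearing arylethanol triethylsilyl ether F3. Bu4NF removes the silyl group and gives 24, where the route is rejoined.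

Second, step 17. Conjugate reduction of the doubly ortho-substituted chromone may be slow, and facial discrimination in the ketone reduction may be poor next to the C5 acetal and the bulky C3 aryl group; the outcome would be incomplete conversion or low enantio- and diastereoselectivity. Fallback, from 34 back to 37: asymmetric catalysis is replaced by resolution. Conjugate reduction of 34 with LiBH(s-Bu)3 (THF, −78 °C) should give racemic isoflavanone 35, here isolated. Preparative chromatography on a chiral stationary phase separates 37 from the (3R)-isoflavanone F4, and F4 is returned to 35 by base-induced racemisation (DBU) for another pass. Steps 17 and 18 are bypassed.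

Third, step 19. Acid-catalysed enolisation at C3 during the cleavage of four acetals would erode the enantiomeric purity. Fallback, from 34 back to 38: the acid step is moved to the achiral isoflavone and the last deprotection is done with fluoride. HCl in MeOH converts 34 into the tetrahydroxyisoflavone F5, and TBSOTf with 2,6-lutidine silylates all five hydroxyl groups to the pentakis(tert-butyldimethylsilyl) isoflavone F6. Transfer hydrogenation as in step 17 gives the cis-isoflavanol F7, and Dess–Martin oxidation gives the (3S)-isoflavanone F8. HF·pyridine buffered with pyridine (THF, 0 °C to rt) then removes the silyl groups under nearly neutral conditions and gives 38.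

**Further compounds**

F1 | step 8 | methyl 2-[2,4-bis(methoxymethoxy)phenyl]acetate | COCOc1ccc(CC(=O)OC)c(OCOC)c1
F2 | step 8 | 2-[2,4-bis(methoxymethoxy)phenyl]ethanol | COCOc1ccc(CCO)c(OCOC)c1
F3 | step 8 | 2-{3-[(2E)-3,7-dimethyl-7-(triethylsilyloxy)oct-2-en-1-yl]-2,4-bis(methoxymethoxy)phenyl}ethan-1-ol | C/C(=C\Cc1c(OCOC)ccc(CCO)c1OCOC)CCCC(C)(C)O[Si](CC)(CC)CC
F4 | step 17 | (3R)-3-{3-[(2E)-7-hydroxy-3,7-dimethyloct-2-en-1-yl]-2,4-bis(methoxymethoxy)phenyl}-5,7-bis(methoxymethoxy)chroman-4-one | C/C(=C\Cc1c(OCOC)ccc([C@@H]2COc3cc(OCOC)cc(OCOC)c3C2=O)c1OCOC)CCCC(C)(C)O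
F5 | step 19 | 5,7-dihydroxy-3-{2,4-dihydroxy-3-[(2E)-7-hydroxy-3,7-dimethyloct-2-en-1-yl]phenyl}-4H-chromen-4-one | C/C(=C\Cc1c(O)ccc(C2=COc3cc(O)cc(O)c3C2=O)c1O)CCCC(C)(C)O
F6 | step 19 | 5,7-bis(tert-butyldimethylsilyloxy)-3-{2,4-bis(tert-butyldimethylsilyloxy)-3-[(2E)-7-(tert-butyldimethylsilyloxy)-3,7-dimethyloct-2-en-1-yl]phenyl}-4H-chromen-4-one | C/C(=C\Cc1c(O[Si](C)(C)C(C)(C)C)ccc(C2=COc3cc(O[Si](C)(C)C(C)(C)C)cc(O[Si](C)(C)C(C)(C)C)c3C2=O)c1O[Si](C)(C)C(C)(C)C)CCCC(C)(C)O[Si](C)(C)C(C)(C)C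
F7 | step 19 | (3S,4S)-5,7-bis(tert-butyldimethylsilyloxy)-3-{2,4-bis(tert-butyldimethylsilyloxy)-3-[(2E)-7-(tert-butyldimethylsilyloxy)-3,7-dimethyloct-2-en-1-yl]phenyl}chroman-4-ol | C/C(=C\Cc1c(O[Si](C)(C)C(C)(C)C)ccc([C@H]2COc3cc(O[Si](C)(C)C(C)(C)C)cc(O[Si](C)(C)C(C)(C)C)c3[C@H]2O)c1O[Si](C)(C)C(C)(C)C)CCCC(C)(C)O[Si](C)(C)C(C)(C)C
F8 | step 19 | (3S)-5,7-bis(tert-butyldimethylsilyloxy)-3-{2,4-bis(tert-butyldimethylsilyloxy)-3-[(2E)-7-(tert-butyldimethylsilyloxy)-3,7-dimethyloct-2-en-1-yl]phenyl}chroman-4-one | C/C(=C\Cc1c(O[Si](C)(C)C(C)(C)C)ccc([C@H]2COc3cc(O[Si](C)(C)C(C)(C)C)cc(O[Si](C)(C)C(C)(C)C)c3C2=O)c1O[Si](C)(C)C(C)(C)C)CCCC(C)(C)O[Si](C)(C)C(C)(C)C
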